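## Analysis of the target

The target 23 is a eudesmane, a trans-fused decalin. Ring A (C1–C5 and C10) carries the (S)-3-methylpentanoate on C3 and a tertiary carbinol with the C15 methyl on C4. Ring B (C5–C10) carries the C8 ketone conjugated to the C7 isopropylidene group. The ring stereocentres are C3 (α-acyloxy, axial), C4 (α-OH equatorial, β-methyl axial), C5 (α-H) and C10 (β-methyl, C14). The two oxygens are cis, the C15 and C14 methyls are syn-diaxial on the β face, and H5 is trans to C14. A fifth, isolated centre lies in the acyl chain and is best bought. The tetrasubstituted enone and the ester next to a free tertiary alcohol are the sensitive groups, so both are introduced late. The hard part is the quaternary C10 in one absolute sense and trans to H5, in a skeleton whose remaining stereocentres all sit on ring A. The strategy rests on reading C14 as the third carbon of a cyclopropane spanning C5 and C10 next to a C4 carbonyl. Without C14, C15 and the isopropylidene carbons, what remains is the reduced skeleton of 6-methoxy-1-tetralone (1), with oxygen already at C4 and C8.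

## Retrosynthetic reasoning

Ester. The C3–O acyl bond of 23 is cut first, giving diol 21 and acid 22. The side-chain stereocentre then comes from a commercial acid, and the acyl group is never exposed to base or to migration onto the C4 hydroxyl. The forward step only has to acylate a secondary hydroxyl next to a tertiary one.

Diol. Both C–O bonds at C3 and C4 of 21 are removed together, leading to diene-one 20. A syn-dihydroxylation sets two stereocentres at once, and the axial C14 methyl should send the oxidant to the α face. The forward reaction must also prefer the electron-rich C3=C4 alkene over the enone alkene.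

Isopropylidene. The C7=C11 bond of 20 is cut as an aldol condensation, through aldol 18 back to ketone 15 and acetone (16). The forward reaction has to enolise the C8 ketone towards C7 and not towards C9, which is helped by C9 being flanked by the quaternary C10.

C4 methyl and C8 mask. Ketone 15 is traced to its dioxolane 14, and the C4–C15 bond is cut as a cross-coupling of enol triflate 13, which comes from ketone 11. This places the trisubstituted alkene exactly at C3=C4 and uses the C4 carbonyl that the key sequence leaves behind. The forward enolisation must be kinetic, towards C3, so that C5 is not disturbed.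

Angular methyl. In 11 the C14 methyl and the C5 hydrogen are reconnected, in the retro sense, to the cyclopropyl ketone 9 through enolate 10. This converts the quaternary methyl problem into a cyclopropane problem. The forward reduction must break C5–C14 and not the in-ring C5–C10 bond, and C5 must end up with its hydrogen on the α face.

Key disconnection. Ketone 9 is the oxidation product of carbinol 8, and in 8 the C10–C14 and C5–C14 bonds are cut back to allylic alcohol 5 and diiodomethane (6). The cut is made here because the tetrasubstituted alkene of 5 sits exactly at the ring fusion and its neighbouring carbinol can carry the absolute configuration. The forward reaction must deliver the methylene to the β face only.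

Precursor. The C5=C10 alkene and the masked C8 ketone of 5 are what a Birch reduction leaves of an anisole ring, so 5 goes back through enol ether 4 to benzylic alcohol 2. The carbinol of 2 is cut back to ketone 1 by an enantioselective reduction. This gives the precursor in three steps from a commercial tetralone.

## Alternatives that were turned down

Alternative 1: The C9–C10 bond is cut in a cross-conjugated dienone, so ring B is closed by dearomatisation of a phenol. In the forward sense the allylic carbonate A1, a 2,4-dimethylphenol with a side chain on C3, is ionised by Pd2(dba)3 (zerovalent palladium) and a chiral phosphine. The para carbon of the phenol attacks the π-allyl unit and gives dienone A2 with the quaternary C10 and an exocyclic methylene at C8. In its favour, C10 is set by the catalyst in the ring-forming step, and C15 and the C3 oxygen are present from the start, so no enol triflate or methyl coupling is needed. On these points it is stronger than the chosen route. Against it, the new stereocentre lies on the nucleophile, far from the ligand, and the π-allyl unit is symmetric, so enantiofacial control of the phenol is hard to secure. O-allylation can also compete. Downstream, A2 needs two different alkene reductions in ring A with trans control at C5, an α-hydroxylation at C4, an axial reduction at C3 and cleavage of the methylene. The chosen route offers instead a stereocentre from a dependable ketone reduction, relayed intramolecularly, and a ring A that is oxidised only once.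

Alternative 2: The C5–C10 and C6–C7 bonds are cut together, so both rings arise from the acyclic dienyne ketone A3. Forward, a chiral oxazaborolidinium Lewis acid activates the ynone, which adds across the silyloxydiene to give bicyclic dienone A4 with the quaternary C10, the C4 ketone and a masked C8 ketone. Its ring construction is more economical than anything in the chosen route: two rings and two C–C bonds in one step. Against it, the diene terminus that becomes C10 is 1,1-disubstituted, so one substituent must point inwards in the reactive s-cis conformer and the cycloaddition is slowed. A3 also needs a stereodefined trisubstituted silyloxydiene and a sensitive terminal ynone, which costs several steps. A4 then needs conjugate reduction of C5=C6 with the same C5 question that the chosen route faces. The chosen route offers a three-step precursor and a quaternary centre set by an intramolecular, face-bound delivery.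

Alternative 3: The C3–C4 bond is cut, so ring A is closed last by a crossed benzoin reaction. Forward, a chiral triazolium-derived carbene converts the aldehyde of keto-aldehyde A5 into an acyl anion equivalent that adds to the methyl ketone and gives ketol A6. This has the strongest endgame: C15, the C4 carbinol and the C3 oxygen arrive in one step, without triflate, coupling or osmium. Its weakness is that A5 must already contain the quaternary C10 and the adjacent C5 centre in the right relative and absolute sense, so the hardest problem of the target is only moved earlier. The C4 configuration also depends on which ketone face the acyl anion attacks, and the addition is reversible. The chosen route solves the C10 problem directly and fixes C3 and C4 by a substrate-controlled dihydroxylation.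

Key step: step 4

Remark on the chemistry: eudesmane numbering is used; β is the face of the C10 methyl (C14) and α the opposite face. The target is read as 3α-acyloxy, 4α-hydroxy-4β-methyl, 5α-H, 10β-methyl.

## Route

Step 1
Reactants: 1 6-methoxy-3,4-dihydronaphthalen-1(2H)-one (6-methoxy-1-tetralone)
Product: 2 (S)-6-methoxy-1,2,3,4-tetrahydronaphthalen-1-ol
Conditions: RuCl[(S,S)-TsDPEN](p-cymene) (1 mol%), HCO2H/Et3N (5:2), 40 °C
Reagents that add atoms: none
Why: Noyori asymmetric transfer hydrogenation of an aryl ketone; with the (S,S)-TsDPEN ligand the hydride is delivered to the face that gives the (S)-benzylic alcohol, the sense known for 1-tetralones. This carbinol (later C4, β-OH) is the only ring stereocentre set by a chiral reagent.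

Step 2
Reactants: 2 (S)-6-methoxy-1,2,3,4-tetrahydronaphthalen-1-ol
Product: 4 (S)-6-methoxy-1,2,3,4,5,8-hexahydronaphthalen-1-ol, via lithium alkoxide 3 (not isolated)
Conditions: n-BuLi (1.0 equiv), THF, −78 °C; then Li, NH3(l), t-BuOH, −78 to −33 °C; NH4Cl
Reagents that add atoms: none
Why: Birch reduction of the anisole ring leaves the methyl enol ether and the tetrasubstituted ring-fusion alkene. Benzylic C–O hydrogenolysis should be held back because the oxygen is present as alkoxide 3, its carbon sits para to the methoxy group where the radical anion carries little charge, and t-BuOH is too weak an acid to protonate the alkoxide appreciably.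

Step 3
Reactants: 4 (S)-6-methoxy-1,2,3,4,5,8-hexahydronaphthalen-1-ol
Product: 5 8,8-ethylenedioxy-11,12,13,14,15-pentanoreudesm-5(10)-en-4β-ol
Conditions: HOCH2CH2OH (5 equiv), PPTS (5 mol%), CH2Cl2, 0 °C to rt
Reagents that add atoms: ethylene glycol, OCCO
Why: Acid-catalysed transketalisation of a methyl enol ether: protonation at C7 gives the oxocarbenium ion at C8, which the diol traps, so no free ketone forms and the C5=C10 alkene cannot move into conjugation. The weak acid and low temperature are chosen to spare the ionisable allylic carbinol.

Step 4
Reactants: 5 8,8-ethylenedioxy-11,12,13,14,15-pentanoreudesm-5(10)-en-4β-ol; 6 diiodomethane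
Product: 8 8,8-ethylenedioxy-5β,10β-methano-11,12,13,14,15-pentanoreudesman-4β-ol, via ethylzinc alkoxide 7 (not isolated)
Conditions: Et2Zn (2.5 equiv), CH2I2 (5 equiv), CH2Cl2, −10 °C to rt; aq. NH4Cl
Reagents that add atoms: none
Why: Hydroxyl-directed Simmons–Smith cyclopropanation in the Furukawa variant. Et2Zn deprotonates the carbinol to ethylzinc alkoxide 7, which exchanges with diiodomethane (6) to an alkoxide-bound iodomethylzinc carbenoid. The carbenoid transfers CH2 to the C5=C10 alkene through the butterfly transition state in a concerted, stereospecific [2+1] addition that forms C10–C14 and C5–C14 at once; the cyclopropane is the only ring closed, and it closes by this concerted addition. The closest known reactions are the syn-selective zinc-carbenoid cyclopropanations of cyclohex-2-enols and of octalin-1-ols with the alkene at the ring fusion. C5 and C10 are both set by the C4–O–Zn tether, which reaches only the oxygen-bearing β face, and their cis relationship is enforced by the three-membered ring. The selectivity needed is facial: the anionic alkoxide binds zinc far better than the neutral dioxolane oxygens, which lie symmetrically on both faces, so α attack should not compete. Chemoselectivity is not in question because 5 has a single alkene, and an electron-rich tetrasubstituted alkene is a good partner for the electrophilic carbenoid despite its hindrance.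

Step 5
Reactants: 8 8,8-ethylenedioxy-5β,10β-methano-11,12,13,14,15-pentanoreudesman-4β-ol
Product: 9 8,8-ethylenedioxy-5β,10β-methano-11,12,13,14,15-pentanoreudesman-4-one
Conditions: Dess–Martin periodinane, NaHCO3, CH2Cl2, 0 °C to rt
Reagents that add atoms: none
Why: Dess–Martin oxidation of a secondary cyclopropyl carbinol under buffered conditions avoids cyclopropylcarbinyl cation rearrangement. The C4 stereocentre has done its work and is erased; C5 and C10 keep their configuration.

Step 6
Reactants: 9 8,8-ethylenedioxy-5β,10β-methano-11,12,13,14,15-pentanoreudesman-4-one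
Product: 11 8,8-ethylenedioxy-11,12,13,15-tetranor-5α-eudesman-4-one, via lithium Δ4-enolate 10 (not isolated)
Conditions: Li, NH3(l), THF, −78 °C; NH4Cl; then NaOMe (cat.), MeOH, rt
Reagents that add atoms: none
Why: Dissolving-metal reductive cleavage of a conjugated cyclopropyl ketone: the ketyl opens the C5–C14 bond, which lies nearly parallel to the carbonyl π orbital, and not the in-ring C5–C10 bond; ammonia protonates C14 to the methyl group while the ketone is protected as enolate 10. Protonation of 10 at C5 anti to the axial C14 methyl should give the trans-fused ketone; methoxide equilibration, expected to lie modestly on the trans side, lets any cis epimer be separated and recycled.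

Step 7
Reactants: 11 8,8-ethylenedioxy-11,12,13,15-tetranor-5α-eudesman-4-one
Product: 13 8,8-ethylenedioxy-11,12,13,15-tetranor-5α-eudesm-3-en-4-yl trifluoromethanesulfonate, via lithium Δ3-enolate 12 (not isolated)
Conditions: LiN(i-Pr)2, THF, −78 °C; PhNTf2, −78 to 0 °C
Reagents that add atoms: N-phenylbis(trifluoromethanesulfonimide), O=S(=O)(N(c1ccccc1)S(=O)(=O)C(F)(F)F)C(F)(F)F
Why: Kinetic deprotonation at the unhindered C3 methylene, not at the C5 methine beside the quaternary carbon, then O-triflation of enolate 12. Without equilibration C5 is not touched.

Step 8
Reactants: 13 8,8-ethylenedioxy-11,12,13,15-tetranor-5α-eudesm-3-en-4-yl trifluoromethanesulfonate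
Product: 14 8,8-ethylenedioxy-11,12,13-trinor-5α-eudesm-3-ene
Conditions: MeMgBr, Fe(acac)3 (5 mol%), THF/NMP, −30 to 0 °C
Reagents that add atoms: methylmagnesium bromide, C[Mg]Br
Why: Iron-catalysed Kumada-type cross-coupling of an alkenyl triflate with a methyl Grignard reagent; the alkene position is fixed by the triflate and the ketal is inert.

Step 9
Reactants: 14 8,8-ethylenedioxy-11,12,13-trinor-5α-eudesm-3-ene
Product: 15 11,12,13-trinor-5α-eudesm-3-en-8-one
Conditions: 1 M HCl, THF, rt
Reagents that add atoms: water, O
Why: Acid hydrolysis of the dioxolane; the isolated trisubstituted alkene is stable to dilute acid at room temperature.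

Step 10
Reactants: 15 11,12,13-trinor-5α-eudesm-3-en-8-one; 16 acetone
Product: 18 11-hydroxy-5α,7αH-eudesm-3-en-8-one, via lithium Δ7-enolate 17 (not isolated)
Conditions: LiN(i-Pr)2, THF, −78 °C; acetone, −78 °C; aq. NH4Cl at −78 °C
Reagents that add atoms: none
Why: Kinetic enolate formation on the C7 side (C9 is neopentylic) and aldol addition to acetone (16), quenched cold to limit retro-aldol. The C7 configuration, drawn as the equatorial 7β epimer, is of no consequence because it is lost in step 11.

Step 11
Reactants: 18 11-hydroxy-5α,7αH-eudesm-3-en-8-one
Product: 20 5α-eudesma-3,7(11)-dien-8-one, via mesylate 19 (not isolated)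
Conditions: MsCl, Et3N, CH2Cl2, 0 °C; then DBU, rt
Reagents that add atoms: none
Why: Mesylation of the tertiary aldol hydroxyl and base-induced E1cB elimination through the C7 enolate place the new alkene in conjugation as the isopropylidene ketone.

Step 12
Reactants: 20 5α-eudesma-3,7(11)-dien-8-one
Product: 21 3α,4α-dihydroxy-5α-eudesm-7(11)-en-8-one
Conditions: OsO4 (2 mol%), NMO (1.1 equiv), acetone/H2O, 0 °C to rt
Reagents that add atoms: osmium tetroxide, O=[Os](=O)(=O)=O; N-methylmorpholine N-oxide, C[N+]1([O-])CCOCC1; water, O
Why: Upjohn dihydroxylation; electrophilic OsO4 selects the electron-rich trisubstituted C3=C4 alkene over the electron-poor, tetrasubstituted enone alkene. The axial C14 methyl blocks the β face of ring A, so the cis-diol is delivered to the α face and sets C3 (α-OH) and C4 (α-OH, β-methyl).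

Step 13
Reactants: 21 3α,4α-dihydroxy-5α-eudesm-7(11)-en-8-one; 22 (S)-3-methylpentanoic acid
Product: 23 4α-hydroxy-8-oxo-5α-eudesm-7(11)-en-3α-yl (S)-3-methylpentanoate
Conditions: DCC, DMAP (cat.), CH2Cl2, 0 °C to rt
Reagents that add atoms: none
Why: Steglich esterification; the secondary C3 hydroxyl is acylated while the tertiary C4 hydroxyl is inert under these conditions. The stereocentre of the acid is β to the carboxyl group and cannot epimerise.

## Compound list

1 | 6-methoxy-3,4-dihydronaphthalen-1(2H)-one | COc1ccc2c(c1)CCCC2=O | starting material
2 | (S)-6-methoxy-1,2,3,4-tetrahydronaphthalen-1-ol | O[C@H]1CCCc2cc(OC)ccc12 | intermediate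
3 | lithium (S)-6-methoxy-1,2,3,4-tetrahydronaphthalen-1-olate | [Li]O[C@H]1CCCc2cc(OC)ccc12 | intermediate
4 | (S)-6-methoxy-1,2,3,4,5,8-hexahydronaphthalen-1-ol | O[C@H]1CCCC2=C1CC=C(OC)C2 | intermediate
5 | 8,8-ethylenedioxy-11,12,13,14,15-pentanoreudesm-5(10)-en-4β-ol, (5'S)-3',4',5',6',7',8'-hexahydro-1'H-spiro[1,3-dioxolane-2,2'-naphthalen]-5'-ol | O[C@H]1CCCC2=C1CCC3(C2)OCCO3 | intermediate
6 | diiodomethane | ICI | starting material
7 | ethylzinc 8,8-ethylenedioxy-11,12,13,14,15-pentanoreudesm-5(10)-en-4β-olate | CC[Zn]O[C@H]1CCCC2=C1CCC3(C2)OCCO3 | intermediate
8 | 8,8-ethylenedioxy-5β,10β-methano-11,12,13,14,15-pentanoreudesman-4β-ol ([4.4.1]propellane) | O[C@H]1CCC[C@@]23C[C@@]12CCC4(C3)OCCO4 | intermediate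
9 | 8,8-ethylenedioxy-5β,10β-methano-11,12,13,14,15-pentanoreudesman-4-one | O=C1CCC[C@@]23C[C@@]12CCC4(C3)OCCO4 | intermediate
10 | lithium 8,8-ethylenedioxy-11,12,13,15-tetranoreudesm-4-en-4-olate (10β-methyl) | [Li]OC1=C2CCC3(OCCO3)C[C@@]2(C)CCC1 | intermediate
11 | 8,8-ethylenedioxy-11,12,13,15-tetranor-5α-eudesman-4-one (trans-fused, 10β-methyl) | O=C1CCC[C@]2(C)CC3(OCCO3)CC[C@@H]12 | intermediate
12 | lithium 8,8-ethylenedioxy-11,12,13,15-tetranor-5α-eudesm-3-en-4-olate | [Li]OC1=CCC[C@]2(C)CC3(OCCO3)CC[C@@H]12 | intermediate
13 | 8,8-ethylenedioxy-11,12,13,15-tetranor-5α-eudesm-3-en-4-yl trifluoromethanesulfonate | O=S(=O)(OC1=CCC[C@]2(C)CC3(OCCO3)CC[C@@H]12)C(F)(F)F | intermediate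
14 | 8,8-ethylenedioxy-11,12,13-trinor-5α-eudesm-3-ene | CC1=CCC[C@]2(C)CC3(OCCO3)CC[C@@H]12 | intermediate
15 | 11,12,13-trinor-5α-eudesm-3-en-8-one | CC1=CCC[C@]2(C)CC(=O)CC[C@@H]12 | intermediate
16 | acetone | CC(C)=O | starting material
17 | lithium 11,12,13-trinor-5α-eudesma-3,7-dien-8-olate | CC1=CCC[C@]2(C)CC(O[Li])=CC[C@@H]12 | intermediate
18 | 11-hydroxy-5α,7αH-eudesm-3-en-8-one (7β-(2-hydroxypropan-2-yl)) | CC1=CCC[C@]2(C)CC(=O)[C@@H](C(C)(C)O)C[C@@H]12 | intermediate
19 | 8-oxo-5α,7αH-eudesm-3-en-11-yl methanesulfonate | CC1=CCC[C@]2(C)CC(=O)[C@@H](C(C)(C)OS(C)(=O)=O)C[C@@H]12 | intermediate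
20 | 5α-eudesma-3,7(11)-dien-8-one | CC1=CCC[C@]2(C)CC(=O)C(=C(C)C)C[C@@H]12 | intermediate
21 | 3α,4α-dihydroxy-5α-eudesm-7(11)-en-8-one | O[C@@H]1CC[C@]2(C)CC(=O)C(=C(C)C)C[C@H]2[C@]1(C)O | intermediate
22 | (S)-3-methylpentanoic acid | CC[C@H](C)CC(=O)O | starting material
23 | 4α-hydroxy-8-oxo-5α-eudesm-7(11)-en-3α-yl (S)-3-methylpentanoate (CNP0334363.1) | CC[C@H](C)CC(=O)O[C@@H]1CC[C@]2(C)CC(=O)C(=C(C)C)C[C@H]2[C@]1(C)O | target

## Step count and risk

Total step count: 13. Longest linear sequence: 13 steps, from 1 to 23; compounds 6, 16 and 22 are bought and enter directly.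

Step 4 (key step). The methylene transfer to a tetrasubstituted alkene may be slow. During a long reaction the ZnI2 that builds up can open the dioxolane, or the carbenoid can be delivered from a ketal oxygen, which would erode the facial selectivity. The fallback keeps the relay from C4 to C10 but delivers the carbon as a nucleophile. Alcohol 5 is converted with phenyl isocyanate into the N-phenylcarbamate of 5, F1. Deprotonation with MeLi, addition of CuI and a second equivalent of MeLi should give a carbamate-bound methylcopper species that transfers methyl to C10 in a syn-SN2′ substitution on the β face. The product is 8,8-ethylenedioxy-11,12,13,15-tetranoreudesm-4-ene F2, with the alkene moved to C4=C5. Hydroboration with BH3·THF and oxidation with H2O2/NaOH places boron on the less hindered C4 from the α face, anti to C14, and gives the trans-fused 8,8-ethylenedioxy-11,12,13,15-tetranor-5α-eudesman-4α-ol F3. Dess–Martin oxidation returns to the route at ketone 11, bypassing steps 4 to 6.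

Step 6. Protonation of enolate 10 may show poor facial selectivity, and the thermodynamic preference for the trans ring fusion in an angularly methylated 1-decalone is small. Equilibration may therefore leave a large share of the cis epimer to be separated and recycled. The fallback sets C5 by hydrogenation. Ketone 9 is reduced with Li in NH3 as before, but enolate 10 is silylated with Me3SiCl/Et3N and not protonated, giving the trimethylsilyl enol ether F4. Saegusa–Ito dehydrogenation with Pd(OAc)2 in MeCN can eliminate only towards C6 and should give 8,8-ethylenedioxy-11,12,13,15-tetranoreudesm-5-en-4-one F5. Hydrogenation over Pd/C adds hydrogen to C5 and C6 from the α face, anti to the adjacent angular methyl, and returns to the route at 11. The fallback for step 4 also fixes C5, by hydroboration.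

Step 3. The carbinol is allylic to a tetrasubstituted alkene, and acid may ionise it, with loss of water or substitution by the diol, before the enol ether has been exchanged. The fallback removes the free hydroxyl during the acid step. Alcohol 4 is silylated with t-BuPh2SiCl/imidazole to the silyl ether of 4, F6. Ketalisation under the same conditions gives the silyl ether of 5, F7, and Bu4NF returns to the route at 5.

Step 10. Proton transfer from acetone to enolate 17 and retro-aldol cleavage on warming may leave much of ketone 15 unchanged. The fallback replaces the reversible lithium aldol by a Lewis-acid-mediated one. Ketone 15 is converted with LiN(i-Pr)2 and Me3SiCl into the C7–C8 trimethylsilyl enol ether F8. Mukaiyama aldol addition of F8 to acetone (16) with TiCl4 in CH2Cl2 at −78 °C is made irreversible by silyl transfer and returns to the route at aldol 18.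

## Further compounds

F1 | step 4 | 8,8-ethylenedioxy-11,12,13,14,15-pentanoreudesm-5(10)-en-4β-yl N-phenylcarbamate | O=C(Nc1ccccc1)O[C@H]1CCCC2=C1CCC3(C2)OCCO3
F2 | step 4 | 8,8-ethylenedioxy-11,12,13,15-tetranoreudesm-4-ene (10β-methyl) | C1=C2CCC3(OCCO3)C[C@@]2(C)CCC1
F3 | step 4 | 8,8-ethylenedioxy-11,12,13,15-tetranor-5α-eudesman-4α-ol | O[C@@H]1CCC[C@]2(C)CC3(OCCO3)CC[C@@H]12
F4 | step 6 | 8,8-ethylenedioxy-4-(trimethylsilyloxy)-11,12,13,15-tetranoreudesm-4-ene | C[Si](C)(C)OC1=C2CCC3(OCCO3)C[C@@]2(C)CCC1
F5 | step 6 | 8,8-ethylenedioxy-11,12,13,15-tetranoreudesm-5-en-4-one | O=C1CCC[C@]2(C)CC3(OCCO3)CC=C12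
F6 | step 3 | (S)-tert-butyl[(6-methoxy-1,2,3,4,5,8-hexahydronaphthalen-1-yl)oxy]diphenylsilane | CC(C)(C)[Si](c1ccccc1)(c1ccccc1)O[C@H]1CCCC2=C1CC=C(OC)C2
F7 | step 3 | 4β-(tert-butyldiphenylsilyloxy)-8,8-ethylenedioxy-11,12,13,14,15-pentanoreudesm-5(10)-ene | CC(C)(C)[Si](c1ccccc1)(c1ccccc1)O[C@H]1CCCC2=C1CCC3(C2)OCCO3
F8 | step 10 | 8-(trimethylsilyloxy)-11,12,13-trinor-5α-eudesma-3,7-diene | CC1=CCC[C@]2(C)CC(O[Si](C)(C)C)=CC[C@@H]12
A1 | alternative 1 | 3-[3-(methoxycarbonyloxymethyl)but-3-enyl]-2,4-dimethylphenol | COC(=O)OCC(=C)CCc1c(C)ccc(O)c1C
A2 | alternative 1 | 8-methylidene-11,12,13-trinoreudesma-1,4-dien-3-one | O=C1C=C[C@]2(C)CC(=C)CCC2=C1C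
A3 | alternative 2 | (E)-9-(tert-butyldimethylsilyloxy)-7-methyldeca-7,9-dien-1-yn-3-one | C#CC(=O)CCC/C(C)=C/C(=C)O[Si](C)(C)C(C)(C)C
A4 | alternative 2 | 8-(tert-butyldimethylsilyloxy)-11,12,13,15-tetranoreudesma-5,8-dien-4-one | O=C1CCC[C@]2(C)C=C(O[Si](C)(C)C(C)(C)C)CC=C12
A5 | alternative 3 | 8,8-ethylenedioxy-4-oxo-3,4-seco-11,12,13-trinor-5α-eudesman-3-al | O=CCC[C@]1(C)CC2(OCCO2)CC[C@H]1C(C)=O
A6 | alternative 3 | 4α-hydroxy-11,12,13-trinoreudesmane-3,8-dione 8-ethylene ketal | O=C1CC[C@]2(C)CC3(OCCO3)CC[C@H]2[C@]1(C)O
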